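We start from amounts in millimolar, since percentages hide what the earlier runs share.

| flask | starting material | second substrate | partner | free catalyst | remark | time |
|---|---|---|---|---|---|---|
| dawn | 0.25 mM | 0.50 mM | 0.25 mM | 50 µM | run made earlier |  |
| dusk | 1 mM | 0.50 mM | 0.25 mM | 50 µM | run made earlier |  |
| midnight | 0.50 mM | 0.25 mM | 0.25 mM | 50 µM | run made earlier |  |
| flask | 0.50 mM | 0.500 mM | 0.250 mM | 50 µM |  | 2.5 min |

| run | time / min | target / % | catalyst intermediate A / % | starting material / % |
|---|---|---|---|---|
| dawn | 0.250 | 67.9 | 5.0 | 26.7 |
| dawn | 0.417 | 77.8 | 3.9 | 18.7 |
| dawn | 0.833 | 84.8 | 3.4 | 12.3 |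
| dawn | 1.50 | 87.0 | 2.6 | 11.2 |
| dawn | 3.00 | 87.2 | 3.0 | 10.0 |
| dusk | 0.667 | 24.9 | 3.3 | 72.1 |
| dusk | 1.33 | 24.1 | 3.8 | 72.0 |
| dusk | 2.00 | 24.7 | 3.6 | 71.6 |
| dusk | 2.50 | 24.5 | 3.0 | 71.8 |
| dusk | 3.00 | 24.8 | 4.4 | 71.2 |
| midnight | 0.250 | 44.2 | 5.9 | 50.0 |
| midnight | 0.417 | 48.0 | 5.1 | 45.9 |
| midnight | 0.833 | 49.5 | 5.7 | 45.5 |
| midnight | 1.50 | 49.4 | 5.6 | 45.9 |
| midnight | 3.00 | 49.1 | 5.6 | 43.4 |

(scatter of a reading: 0.5 percentage points)

- the reaction counts as stopped when no species that holds the starting material changes by six tenths of a point or more over the second half of the time

- which holds at 2.5 min: what has brought the reaction to rest, or that it has not come to rest (no working catalyst is left / it is still moving / the partner has run out first / all of the starting material has reacted / forward and back rates have come level)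
- target at 2.5 min, in percent of the starting material charged
- catalyst intermediate A at 2.5 min, in percent of the starting material charged

The last target reading of the dusk run comes to 0.248 mM and that of the midnight run, at 1.50 min, to 0.247 mM. These amounts agree within the scatter, although dusk charged 1 mM of starting material and midnight 0.50 mM, and dusk had twice the second substrate. Both stand close to the 0.25 mM of partner charged, so we read one partner used for each target formed. A reagent whose charge caps the product in this way is the limiting reagent.

For the flask, 0.250 mM of partner over 0.50 mM of starting material gives 50.0%. This ratio, the partner ceiling, is the share of the starting material that the partner can turn into target. Control changes hands where the ceiling crosses 100%. Dusk, at 25.0%, read 24.8%, and midnight, at 50.0%, read 49.4%. The dawn run, charged right at the crossing, read 87.2% with 10.0% of starting material beside it, so in the dawn run the ceiling was an upper mark and no more.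

The flask lies well below the crossing, with the ceiling of midnight and the second substrate of dusk. Midnight's target was flat by 0.833 min, well before the asked 2.5 min. We therefore expect the partner to give out first, target a little under the ceiling, and catalyst intermediate A near midnight's 5.6%.

The forecast gave 49.4% of target, 5.6% of catalyst intermediate A and "the partner has run out first", holding that “the partner sets the ceiling”.

The flask gives 47.9% of target and 5.55% of catalyst intermediate A at 2.5 min, with 0% of the partner left, so the partner has run out first. The steps behind it are these:

    second substrate + free catalyst ⇌ catalyst intermediate B (K = 780 M⁻¹, k = 41000 M⁻¹ s⁻¹)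
    starting material + free catalyst ⇌ catalyst intermediate A (K = 7400 M⁻¹, k = 16000 M⁻¹ s⁻¹)
    partner + catalyst intermediate B → free catalyst + second product (k = 1100 M⁻¹ s⁻¹)
    partner + catalyst intermediate A → free catalyst + target (k = 5100 M⁻¹ s⁻¹)

The target stands 2.1 percentage points under the ceiling of 50.0%, and the second product, 0.0103 mM at 2.50 min, equals 2.06% of the starting material charged. In the neighbouring flask with 0.12 mM of starting material, the same ratio gives 208%, past the crossing. There the starting material ran out first, with 0.023% of it left unbound, target at >99.9% and 6.5% of the partner's charge still present.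

Readings and results stem from a simulated flask for an exercise; the scatter is artificial.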